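## Analysis of the target

Target 33 joins an oxolane (O1, C2, C3, C4, C5) to a 2,3-dihydrobenzofuran (O1', C2', C3', C3a', C4'–C7', C7a') through the C2–C5' bond. The oxolane carries the aryl group at C2, CH2OH at C3 and, at the fully substituted C4, a tertiary hydroxyl and a 4-hydroxy-3-methoxybenzyl group; its three carbon substituents lie on one face and the hydroxyl on the other (2R,3R,4S in this numbering), so C2/C3 is cis. The dihydrobenzofuran carries a guaiacyl group at C2' and CH2OH at C3', again cis (2'R,3'R), with a methoxy group at C7'. The two stereo-clusters are insulated from each other by the arene, so each needs its own source of absolute configuration. The sensitive groups are the two free phenols and the two benzylic C–O bonds (C2–O1 and C2'–O1'), each para to an oxygen-bearing arene carbon and therefore open to acid ionisation (epimerisation towards trans) and to hydrogenolysis. The hard parts are the two contra-thermodynamic cis relationships, the quaternary carbinol C4, and the fact that a C3' carbonyl derivative is β-aryloxy: it cannot be enolised without E1cB opening of the furan ring, so cis at C2'/C3' must be made kinetically and cannot be corrected later. The strategy rests on one feature: C3' bears exactly one exocyclic carbon and is bonded directly to arene carbon C3a', the pattern left when the carbonyl carbon of a flavanone is pushed out of the pyranone ring as an ester carbon while the flavanone C2 stereocentre becomes C2'.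

## Retrosynthetic reasoning

33 to 32 to 31. The last two operations change no skeletal bond: the phenols of 33 come from hydrogenolysis of the two aryl benzyl ethers of 32, and the three aliphatic hydroxyls of 32 from fluoride cleavage of the silyl ethers of 31. Benzyl is kept only on phenolic oxygen, where it is cleaved fastest, because the C2–O1 and C2'–O1' bonds are themselves benzylic.

31 to 29. The C2–H bond is cut, leading to hemiketal 29. The forward step is an ionic hydrogenation through oxocarbenium ion 30. Hydride should arrive on the face away from the C3 and C4 carbon substituents, which is the face that gives the 2,3-cis oxolane, so C2 needs no chirality source of its own.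

29 to 14 and 27. The C2–C5' bond is cut between the two stereo-clusters: aryllithium 28, from bromide 14, adds to the carbonyl of lactone 27. This makes the route convergent and puts all oxolane stereocentres into a small fragment made from cheap materials. An umpolung union at the same bond (a sulfur-stabilised acyl anion equivalent of the aryl unit opening epoxide 22 at C3) would ask a tertiary carbanion to attack a secondary carbon flanked by a quaternary centre, and is not used.

27 to 26 to 25 to 23. These are oxidation-state and protecting-group changes only. The lactone carbonyl C2 is traced back through lactol 25 and aldehyde 24 to the terminal alkene of 23, so that C2 can be introduced as a small, non-basic vinyl nucleophile.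

23 to 22. The C2–C3 bond is cut: a vinyl copper reagent opens epoxy alcohol 22 at C3 with inversion. C4 is fully substituted, so C3 is the only carbon open to SN2 attack, and the epoxide oxygen becomes the tertiary C4 hydroxyl with its configuration untouched.

22 to 21. Both epoxide C–O bonds are cut. Asymmetric epoxidation of the (E)-trisubstituted allylic alcohol 21 sets C3 and C4 together under reagent control; the (E) geometry, after inversion at C3, translates into the cis relation of CH2O at C3 and benzyl at C4.

21 to 20 to 18 and 19, 18 to 16 and 17, 16 to 15. The trisubstituted alkene is cut by an olefination between phosphonate 18 and aldehyde 19; 18 comes from alkylation of 17 with bromide 16, made from alcohol 15.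

14 to 13 to 12. The C3' hydroxymethyl group is traced to the ester of 12 (reduction, then silylation). The aryl bromide is carried unchanged as the latent nucleophile.

12 to 9 (key disconnection). The C3'–C3a' bond is cut and C3a' is reconnected to the ester carbon, which becomes the ketone carbon of 3-diazoflavanone 9. Forward, loss of N2 with 1,2-shift of the aryl carbon contracts the pyranone to the dihydrofuran, and the ester carbon is expelled as a ketene. C2' is inherited from 9 and directs the protonation that sets C3'.

9 to 8 to 7. The diazo group is traced to an oxime and then to the α-methylene group of flavanone 7. Nitrosation runs through the enol under acid, so the flavanone enolate, which opens the ring and racemises C2, is avoided.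

7 to 5 and 6. The C2–aryl bond is cut: catalytic asymmetric conjugate addition of boronic acid 6 to chromone 5 creates the single catalytic stereocentre of the arene half.

5 to 2 and 3, 2 to 1. The chromone C2 carbon comes from amide acetal 3 via enaminone 4; the bromine that later becomes C5'–Li is placed para to the phenol of 1.

## Alternatives that were turned down

Alternative 1: Disconnection at O1–C2/C2–H of the oxolane, with the complete skeleton, cis-dihydrobenzofuran included, carried as γ-hydroxy aryl ketone A2.
- Forward key step: A2 closes to its lactol, a Lewis acid ionises it, and a silane delivers hydride to C2 to give silylated target A1.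
- For: this reaction type is well established for 2-aryl oxolanes, is convergent, and hydride should come anti to the C3 substituent and give the required 2,3-cis ring. On reliability of the named step it is stronger than the chosen key step.
- Against: as the central idea it sets one of five stereocentres and closes the easier ring. A2 must already contain the contra-thermodynamic cis-dihydrobenzofuran and the C3/C4 pair, for which it offers nothing, and the acid-sensitive C2'–O1' bond still meets the Lewis acid.
- Comparison: the chosen strategy keeps this cyclisation as a supporting step (step 19) and spends its key step on the part of the molecule this alternative leaves open.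

Alternative 2: Disconnection of C2'–aryl and C3'–carbonyl across the furan C2'=C3' bond of benzofuran A4, with aryl iodide A5.
- Forward key step: zerovalent palladium with a chiral phosphine adds the aryl group of A5 to C2' of A4, and the benzylic palladium species at C3' is intercepted by CO and methanol to give diester A3.
- For: syn carbopalladation followed by CO insertion with retention makes the cis relation a mechanistic necessity, and both stereocentres arise in one step from flat precursors. On these two points (cis by mechanism instead of by face-selective protonation, and step count to the dihydrobenzofuran) it is stronger than the chosen route.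
- Against: intermolecular dearomative arylation of a simple benzofuran must beat the usual C2–H arylation that restores aromaticity. Enantiocontrol would have to be found. The two methyl esters of A3 (C3' and C5') must then be told apart, and the C5' ester must be turned into the carbon that joins the oxolane.
- Comparison: the chosen strategy offers a known reaction type at the key step, one catalytic stereocentre of an established kind, and a C5' bromide that becomes the aryllithium directly.

Alternative 3: Disconnection of the oxolane C2–C3 bond, with α-diazo lactone A7 as precursor.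
- Forward key step: Rh2(OAc)4 forms a carbenoid at C3 of A7 that inserts into the benzylic ether C–H at C2, closing the oxolane onto the lactone to give furofuranone A6.
- For: the C–H bond is activated by oxygen and by the arene, five-membered insertion is the favoured mode, and the cis ring fusion locks C3 against C4. It makes C2–C3, the ring and two stereocentres at once, which is more direct than the three steps (union, reduction, deprotection) the chosen route spends on the oxolane.
- Against: the aryl group at C2 must end up endo, on the concave face of the bicycle, against the steric preference. The ether oxygen (ylide formation) and the electron-rich arenes (cyclopropanation) compete for the carbenoid. A7 already needs the cis-dihydrobenzofuran and a stereodefined quaternary lactone. The final hydrogenolysis of the lactone benzylic C–O bond must spare the C2–O1 and C2'–O1' bonds, which are benzylic as well.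
- Comparison: it is longer and leaves two open selectivity questions where the chosen route uses an aryllithium addition and an ionic hydrogenation of known stereochemical course.

Key step: step 6

Assumption: (S)-t-BuPyOx is taken to deliver the aryl group to the face of chromone 5 that gives the (2R)-flavanone, by analogy with its sense of induction on β-substituted cyclic enones; if the opposite sense operates, the (R)-ligand is used.

## Route

Step 1
Reactants: 1 1-(2-hydroxy-3-methoxyphenyl)ethanone
Product: 2 1-(5-bromo-2-hydroxy-3-methoxyphenyl)ethanone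
Conditions: NBS (1.05 equiv), MeCN, 0 °C to rt
Reagents that add atoms: N-bromosuccinimide, O=C1CCC(=O)N1Br
Why: Electrophilic aromatic bromination; the phenol directs para (its ortho positions are occupied) and the acetyl group directs meta to the same carbon, so bromine should enter C5 only.

Step 2
Reactants: 2 1-(5-bromo-2-hydroxy-3-methoxyphenyl)ethanone; 3 N,N-dimethylformamide dimethyl acetal
Product: 5 6-bromo-8-methoxy-4H-chromen-4-one, via enaminone 4 (not isolated)
Conditions: 3 (2 equiv, neat), 95 °C; evaporate; then conc. aq. HCl, CH2Cl2, 40 °C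
Reagents that add atoms: none
Why: Enaminone route to chromones: condensation of the methyl ketone with the amide acetal gives 4, and acid promotes addition of the phenol to the β-carbon with loss of dimethylamine.

Step 3
Reactants: 5 6-bromo-8-methoxy-4H-chromen-4-one; 6 (4-benzyloxy-3-methoxyphenyl)boronic acid
Product: 7 (2R)-2-(4-benzyloxy-3-methoxyphenyl)-6-bromo-8-methoxychroman-4-one
Conditions: Pd(OCOCF3)2 (5 mol%), (S)-4-tert-butyl-2-(pyridin-2-yl)-4,5-dihydrooxazole [(S)-t-BuPyOx] (6 mol%), NH4PF6 (30 mol%), 6 (2 equiv), H2O (5 equiv), ClCH2CH2Cl, 60 °C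
Reagents that add atoms: none
Why: Asymmetric conjugate addition of an arylboronic acid to a chromone under divalent palladium catalysis (transmetalation, enone insertion, protonolysis); the pyridine–oxazoline ligand selects the enone face and sets C2, and because no zerovalent palladium is formed the aryl bromide should stay intact.

Step 4
Reactants: 7 (2R)-2-(4-benzyloxy-3-methoxyphenyl)-6-bromo-8-methoxychroman-4-one
Product: 8 (2S)-2-(4-benzyloxy-3-methoxyphenyl)-6-bromo-3-(hydroxyimino)-8-methoxychroman-4-one (same spatial arrangement at C2 as 7; the descriptor changes because C3 now outranks the aryl group)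
Conditions: isopentyl nitrite (1.5 equiv), HCl (4 M in dioxane, 1 equiv), EtOH–THF, 0 °C to rt
Reagents that add atoms: isopentyl nitrite, CC(C)CCON=O
Why: Acid-catalysed α-nitrosation of a ketone through its enol, followed by tautomerisation to the oxime, a classical reaction of flavanones; no enolate is formed, so the retro-oxa-Michael opening that would racemise C2 is avoided.

Step 5
Reactants: 8 (2S)-2-(4-benzyloxy-3-methoxyphenyl)-6-bromo-3-(hydroxyimino)-8-methoxychroman-4-one
Product: 9 (2S)-2-(4-benzyloxy-3-methoxyphenyl)-6-bromo-3-diazo-8-methoxychroman-4-one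
Conditions: aq. NaOH (2 equiv), conc. aq. NH3, THF, 0 °C; aq. NaOCl added slowly (chloramine formed in the flask); dark
Reagents that add atoms: chloramine (from NaOCl and NH3), NCl
Why: Forster reaction: the oximate nitrogen is aminated by chloramine and loss of water gives the diazo group; C3 has no hydrogen and C2–H is not acidic enough for aqueous hydroxide at 0 °C, so C2 should be untouched.

Step 6
Reactants: 9 (2S)-2-(4-benzyloxy-3-methoxyphenyl)-6-bromo-3-diazo-8-methoxychroman-4-one
Product: 12 methyl (2R,3S)-2-(4-benzyloxy-3-methoxyphenyl)-5-bromo-7-methoxy-2,3-dihydro-1-benzofuran-3-carboxylate (cis ester), via ketene 10 (not isolated), via ester enol 11 (not isolated)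
Conditions: hν (365 nm LEDs), MeOH–THF (4:1), degassed, 0 °C
Reagents that add atoms: methanol, CO
Why: Photochemical Wolff rearrangement with ring contraction: excitation of the s-Z-locked α-diazo ketone expels N2 with concerted 1,2-shift of the aryl carbon C4a from the carbonyl carbon to the diazo carbon, which forms the C3'–C3a' bond and leaves the former carbonyl carbon exocyclic as ketene 10. The closest known reaction type is the light-induced contraction of benzo-fused cyclic 2-diazo ketones (diazoindanones, diazotetralones) to the ester of the next smaller ring. The five-membered ring (O1', C2', C3', C3a', C7a') arises by contraction of the pyranone through this 1,2-shift, not by an end-to-end cyclisation. Methanol adds to 10 to give ester enol 11, and the new stereocentre C3' is set when 11 is protonated at C3' from the face opposite the C2' aryl group, which places CO2Me cis to that group; the controlling element is the C2' stereocentre made in step 3. Three selectivities are needed: migration of C4a in preference to a 1,2-shift of the C2' hydrogen (which would give the flavone) or O–H insertion of a free carbene, secured by the enforced s-Z geometry that favours the concerted path on direct irradiation; cis-selective protonation, secured by the shielding aryl group; and survival of the kinetic cis ester, secured by the neutral medium, in which neither epimerisation nor E1cB opening can start. Light of 365 nm is absorbed by the diazo ketone but not by the aryl bromide or the benzyl ether, and C2' is never deprotonated, so its configuration should be carried over unchanged.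

Step 7
Reactants: 12 methyl (2R,3S)-2-(4-benzyloxy-3-methoxyphenyl)-5-bromo-7-methoxy-2,3-dihydro-1-benzofuran-3-carboxylate
Product: 13 [(2R,3R)-2-(4-benzyloxy-3-methoxyphenyl)-5-bromo-7-methoxy-2,3-dihydro-1-benzofuran-3-yl]methanol (cis)
Conditions: i-Bu2AlH (DIBAL-H, 3 equiv), CH2Cl2, −78 to −40 °C; aq. potassium sodium tartrate
Reagents that add atoms: none
Why: Hydride reduction of the ester to the primary alcohol by a Lewis-acidic, non-basic aluminium hydride at low temperature, so that C3' is not enolised and the cis relation is fixed once the carbonyl is gone; the aryl bromide is inert to this reagent in the cold.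

Step 8
Reactants: 13 [(2R,3R)-2-(4-benzyloxy-3-methoxyphenyl)-5-bromo-7-methoxy-2,3-dihydro-1-benzofuran-3-yl]methanol
Product: 14 tert-butyl{[(2R,3R)-2-(4-benzyloxy-3-methoxyphenyl)-5-bromo-7-methoxy-2,3-dihydro-1-benzofuran-3-yl]methoxy}dimethylsilane
Conditions: t-BuMe2SiCl, imidazole, DMF, rt
Reagents that add atoms: tert-butyldimethylsilyl chloride, CC(C)(C)[Si](C)(C)Cl
Why: Standard silylation of a primary alcohol; it removes the acidic proton before the halogen–lithium exchange of step 18.

Step 9
Reactants: 15 (4-benzyloxy-3-methoxyphenyl)methanol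
Product: 16 1-(benzyloxy)-4-(bromomethyl)-2-methoxybenzene
Conditions: PBr3 (0.4 equiv), Et2O, 0 °C
Reagents that add atoms: phosphorus tribromide, BrP(Br)Br
Why: Conversion of an electron-rich benzylic alcohol into the bromide through its phosphite ester; the aryl benzyl ether is stable to these conditions.

Step 10
Reactants: 16 1-(benzyloxy)-4-(bromomethyl)-2-methoxybenzene; 17 triethyl phosphonoacetate
Product: 18 ethyl 3-(4-benzyloxy-3-methoxyphenyl)-2-(diethoxyphosphoryl)propanoate (racemic)
Conditions: NaH, THF, 0 °C; then 16, rt (17 in excess)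
Reagents that add atoms: none
Why: C-alkylation of the phosphonate-stabilised carbanion with a reactive benzylic bromide; an excess of 17 keeps dialkylation down.

Step 11
Reactants: 18 ethyl 3-(4-benzyloxy-3-methoxyphenyl)-2-(diethoxyphosphoryl)propanoate; 19 (tert-butyldimethylsilyloxy)acetaldehyde
Product: 20 ethyl (E)-2-[(4-benzyloxy-3-methoxyphenyl)methyl]-4-(tert-butyldimethylsilyloxy)but-2-enoate
Conditions: NaH, THF, −20 °C to rt
Reagents that add atoms: none
Why: Horner–Wadsworth–Emmons olefination; with an α-substituted phosphonoacetate the ester should end up trans to the β-substituent, which is the (E)-isomer, and the minor (Z)-isomer is removed by chromatography.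

Step 12
Reactants: 20 ethyl (E)-2-[(4-benzyloxy-3-methoxyphenyl)methyl]-4-(tert-butyldimethylsilyloxy)but-2-enoate
Product: 21 (E)-2-[(4-benzyloxy-3-methoxyphenyl)methyl]-4-(tert-butyldimethylsilyloxy)but-2-en-1-ol
Conditions: i-Bu2AlH (2.2 equiv), CH2Cl2, −78 °C
Reagents that add atoms: none
Why: 1,2-Reduction of an α,β-unsaturated ester to the allylic alcohol; the alkene geometry is retained.

Step 13
Reactants: 21 (E)-2-[(4-benzyloxy-3-methoxyphenyl)methyl]-4-(tert-butyldimethylsilyloxy)but-2-en-1-ol
Product: 22 [(2R,3R)-2-[(4-benzyloxy-3-methoxyphenyl)methyl]-3-[(tert-butyldimethylsilyloxy)methyl]oxiran-2-yl]methanol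
Conditions: Ti(OiPr)4 (10 mol%), D-(−)-diethyl tartrate (12 mol%), t-BuOOH (2 equiv, in decane), 4 Å molecular sieves, CH2Cl2, −20 °C
Reagents that add atoms: tert-butyl hydroperoxide, CC(C)(C)OO
Why: Sharpless asymmetric epoxidation of an (E)-trisubstituted allylic alcohol, a favourable substrate class; the tartrate fixes the face and so sets C3 and C4 together, and the D-(−)-ester is chosen because the L-(+)-ester delivers oxygen to the opposite face.

Step 14
Reactants: 22 [(2R,3R)-2-[(4-benzyloxy-3-methoxyphenyl)methyl]-3-[(tert-butyldimethylsilyloxy)methyl]oxiran-2-yl]methanol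
Product: 23 (2S,3S)-2-[(4-benzyloxy-3-methoxyphenyl)methyl]-3-[(tert-butyldimethylsilyloxy)methyl]pent-4-ene-1,2-diol
Conditions: CH2=CHMgBr (4 equiv), CuI (20 mol%), THF–Et2O, −30 to 0 °C
Reagents that add atoms: vinylmagnesium bromide, C=C[Mg]Br
Why: Copper-catalysed SN2 opening of a 2,3-epoxy alcohol by a vinyl nucleophile; the fully substituted epoxide carbon cannot be attacked, so the vinyl group should enter at C3 with inversion, and the epoxide oxygen becomes the tertiary hydroxyl with C4 unchanged.

Step 15
Reactants: 23 (2S,3S)-2-[(4-benzyloxy-3-methoxyphenyl)methyl]-3-[(tert-butyldimethylsilyloxy)methyl]pent-4-ene-1,2-diol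
Product: 25 (3S,4S)-4-[(4-benzyloxy-3-methoxyphenyl)methyl]-3-[(tert-butyldimethylsilyloxy)methyl]oxolane-2,4-diol (lactol; both anomers), via hydroxy aldehyde 24 (not isolated)
Conditions: O3, CH2Cl2–MeOH, −78 °C, stopped at the first persistent blue; then PPh3, −78 °C to rt
Reagents that add atoms: ozone, [O-][O+]=O
Why: Ozonolysis with reductive work-up; the terminal alkene reacts much faster than the alkoxyarenes at −78 °C, and aldehyde 24 is trapped by the primary hydroxyl as the five-membered lactol, which protects the α-stereocentre C3.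

Step 16
Reactants: 25 (3S,4S)-4-[(4-benzyloxy-3-methoxyphenyl)methyl]-3-[(tert-butyldimethylsilyloxy)methyl]oxolane-2,4-diol
Product: 26 (3S,4S)-4-[(4-benzyloxy-3-methoxyphenyl)methyl]-3-[(tert-butyldimethylsilyloxy)methyl]-4-hydroxyoxolan-2-one
Conditions: PhI(OAc)2 (1.5 equiv), (2,2,6,6-tetramethylpiperidin-1-yl)oxyl (TEMPO, 10 mol%), CH2Cl2, rt
Reagents that add atoms: none
Why: Oxoammonium-mediated oxidation of a lactol to the lactone under neutral conditions; the tertiary alcohol cannot be oxidised and the α-stereocentre is not exposed to base.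

Step 17
Reactants: 26 (3S,4S)-4-[(4-benzyloxy-3-methoxyphenyl)methyl]-3-[(tert-butyldimethylsilyloxy)methyl]-4-hydroxyoxolan-2-one
Product: 27 (3S,4S)-4-[(4-benzyloxy-3-methoxyphenyl)methyl]-3-[(tert-butyldimethylsilyloxy)methyl]-4-(triethylsilyloxy)oxolan-2-one
Conditions: Et3SiOTf, 2,6-lutidine, CH2Cl2, −78 to 0 °C
Reagents that add atoms: triethylsilyl trifluoromethanesulfonate, CC[Si](CC)(CC)OS(=O)(=O)C(F)(F)F
Why: Silylation of a hindered tertiary alcohol with a silyl triflate and a non-nucleophilic base too weak to enolise the lactone; it removes the proton that would otherwise consume the aryllithium.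

Step 18
Reactants: 14 tert-butyl{[(2R,3R)-2-(4-benzyloxy-3-methoxyphenyl)-5-bromo-7-methoxy-2,3-dihydro-1-benzofuran-3-yl]methoxy}dimethylsilane; 27 (3S,4S)-4-[(4-benzyloxy-3-methoxyphenyl)methyl]-3-[(tert-butyldimethylsilyloxy)methyl]-4-(triethylsilyloxy)oxolan-2-one
Product: 29 (3S,4S)-2-[(2R,3R)-2-(4-benzyloxy-3-methoxyphenyl)-3-[(tert-butyldimethylsilyloxy)methyl]-7-methoxy-2,3-dihydro-1-benzofuran-5-yl]-4-[(4-benzyloxy-3-methoxyphenyl)methyl]-3-[(tert-butyldimethylsilyloxy)methyl]-4-(triethylsilyloxy)oxolan-2-ol (hemiketal; both anomers), via aryllithium 28 (not isolated)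
Conditions: 14 (1.2 equiv), t-BuLi (2.0 equiv per 14), THF, −78 °C; then 27, −78 °C; H2O
Reagents that add atoms: none
Why: Bromine–lithium exchange followed by addition of the aryllithium to a lactone carbonyl, the reaction type used for aryl C-glycosides; at −78 °C addition should outrun enolisation, and the cyclic lithium alkoxide does not collapse to a ketone, which prevents a second addition.

Step 19
Reactants: 29 (3S,4S)-2-[(2R,3R)-2-(4-benzyloxy-3-methoxyphenyl)-3-[(tert-butyldimethylsilyloxy)methyl]-7-methoxy-2,3-dihydro-1-benzofuran-5-yl]-4-[(4-benzyloxy-3-methoxyphenyl)methyl]-3-[(tert-butyldimethylsilyloxy)methyl]-4-(triethylsilyloxy)oxolan-2-ol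
Product: 31 (2R,3R,4S)-2-[(2R,3R)-2-(4-benzyloxy-3-methoxyphenyl)-3-[(tert-butyldimethylsilyloxy)methyl]-7-methoxy-2,3-dihydro-1-benzofuran-5-yl]-4-[(4-benzyloxy-3-methoxyphenyl)methyl]-3-[(tert-butyldimethylsilyloxy)methyl]-4-(triethylsilyloxy)oxolane, via oxocarbenium ion 30 (not isolated)
Conditions: Et3SiH (5 equiv), BF3·OEt2 (2 equiv), CH2Cl2, −78 to −50 °C
Reagents that add atoms: none
Why: Ionic hydrogenation of a hemiketal: the Lewis acid ionises C2–OH and the silane reduces the 2-aryl oxocarbenium ion; hydride should come anti to the CH2OSi group at C3 and the benzyl group at C4 and syn to the pseudoaxial C4 silyloxy group (inside attack on the envelope), which sets C2 with the aryl group cis to C3. The low temperature is meant to keep the C2'–O1' bond from ionising, and any partial loss of silyl groups is harmless because step 20 removes them.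

Step 20
Reactants: 31 (2R,3R,4S)-2-[(2R,3R)-2-(4-benzyloxy-3-methoxyphenyl)-3-[(tert-butyldimethylsilyloxy)methyl]-7-methoxy-2,3-dihydro-1-benzofuran-5-yl]-4-[(4-benzyloxy-3-methoxyphenyl)methyl]-3-[(tert-butyldimethylsilyloxy)methyl]-4-(triethylsilyloxy)oxolane
Product: 32 (3S,4R,5R)-5-[(2R,3R)-2-(4-benzyloxy-3-methoxyphenyl)-3-(hydroxymethyl)-7-methoxy-2,3-dihydro-1-benzofuran-5-yl]-3-[(4-benzyloxy-3-methoxyphenyl)methyl]-4-(hydroxymethyl)oxolan-3-ol
Conditions: Bu4NF (5 equiv), THF, 0 °C to rt
Reagents that add atoms: none
Why: Fluoride cleavage of the two primary tert-butyldimethylsilyl ethers and the tertiary triethylsilyl ether; the conditions are non-acidic and should touch no stereocentre.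

Step 21
Reactants: 32 (3S,4R,5R)-5-[(2R,3R)-2-(4-benzyloxy-3-methoxyphenyl)-3-(hydroxymethyl)-7-methoxy-2,3-dihydro-1-benzofuran-5-yl]-3-[(4-benzyloxy-3-methoxyphenyl)methyl]-4-(hydroxymethyl)oxolan-3-ol
Product: 33 (3S,4R,5R)-5-[(2R,3R)-2-(4-hydroxy-3-methoxyphenyl)-3-(hydroxymethyl)-7-methoxy-2,3-dihydro-1-benzofuran-5-yl]-3-[(4-hydroxy-3-methoxyphenyl)methyl]-4-(hydroxymethyl)oxolan-3-ol (target)
Conditions: H2 (1 atm), Pd/C (10%), EtOAc–MeOH, rt, stopped as soon as both benzyl groups are gone
Reagents that add atoms: none
Why: Hydrogenolysis of aryl benzyl ethers, which are cleaved faster than dialkyl or alkyl aryl benzylic ethers; neutral solvent and a short reaction time are meant to spare the C2–O1 and C2'–O1' bonds.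

## Compound list

1 | 1-(2-hydroxy-3-methoxyphenyl)ethanone | CC(=O)c1cccc(OC)c1O | starting material
2 | 1-(5-bromo-2-hydroxy-3-methoxyphenyl)ethanone | CC(=O)c1cc(Br)cc(OC)c1O | intermediate
3 | N,N-dimethylformamide dimethyl acetal | COC(OC)N(C)C | starting material
4 | (E)-1-(5-bromo-2-hydroxy-3-methoxyphenyl)-3-(dimethylamino)prop-2-en-1-one | CN(C)/C=C/C(=O)c1cc(Br)cc(OC)c1O | intermediate (not isolated)
5 | 6-bromo-8-methoxy-4H-chromen-4-one | O=c1ccoc2c(OC)cc(Br)cc12 | intermediate
6 | (4-benzyloxy-3-methoxyphenyl)boronic acid | COc1cc(B(O)O)ccc1OCc1ccccc1 | starting material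
7 | (2R)-2-(4-benzyloxy-3-methoxyphenyl)-6-bromo-8-methoxychroman-4-one | Brc1cc(OC)c2c(c1)C(=O)C[C@H](c1ccc(OCc3ccccc3)c(OC)c1)O2 | intermediate
8 | (2S)-2-(4-benzyloxy-3-methoxyphenyl)-6-bromo-3-(hydroxyimino)-8-methoxychroman-4-one | Brc1cc(OC)c2c(c1)C(=O)C(=NO)[C@H](c1ccc(OCc3ccccc3)c(OC)c1)O2 | intermediate
9 | (2S)-2-(4-benzyloxy-3-methoxyphenyl)-6-bromo-3-diazo-8-methoxychroman-4-one | Brc1cc(OC)c2c(c1)C(=O)C(=[N+]=[N-])[C@H](c1ccc(OCc3ccccc3)c(OC)c1)O2 | intermediate
10 | [2-(4-benzyloxy-3-methoxyphenyl)-5-bromo-7-methoxy-1-benzofuran-3(2H)-ylidene]methanone (ketene; C2' as in 9) | Brc1cc(OC)c2c(c1)C(=C=O)[C@H](c1ccc(OCc3ccccc3)c(OC)c1)O2 | intermediate (not isolated)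
11 | [2-(4-benzyloxy-3-methoxyphenyl)-5-bromo-7-methoxy-1-benzofuran-3(2H)-ylidene](methoxy)methanol (ester enol; C2' as in 9) | Brc1cc(OC)c2c(c1)C(=C(O)OC)[C@H](c1ccc(OCc3ccccc3)c(OC)c1)O2 | intermediate (not isolated)
12 | methyl (2R,3S)-2-(4-benzyloxy-3-methoxyphenyl)-5-bromo-7-methoxy-2,3-dihydro-1-benzofuran-3-carboxylate (cis) | Brc1cc(OC)c2c(c1)[C@H](C(=O)OC)[C@H](c1ccc(OCc3ccccc3)c(OC)c1)O2 | intermediate
13 | [(2R,3R)-2-(4-benzyloxy-3-methoxyphenyl)-5-bromo-7-methoxy-2,3-dihydro-1-benzofuran-3-yl]methanol (cis) | Brc1cc(OC)c2c(c1)[C@H](CO)[C@H](c1ccc(OCc3ccccc3)c(OC)c1)O2 | intermediate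
14 | tert-butyl{[(2R,3R)-2-(4-benzyloxy-3-methoxyphenyl)-5-bromo-7-methoxy-2,3-dihydro-1-benzofuran-3-yl]methoxy}dimethylsilane | Brc1cc(OC)c2c(c1)[C@H](CO[Si](C)(C)C(C)(C)C)[C@H](c1ccc(OCc3ccccc3)c(OC)c1)O2 | intermediate
15 | (4-benzyloxy-3-methoxyphenyl)methanol | OCc1ccc(OCc2ccccc2)c(OC)c1 | starting material
16 | 1-(benzyloxy)-4-(bromomethyl)-2-methoxybenzene | BrCc1ccc(OCc2ccccc2)c(OC)c1 | intermediate
17 | triethyl phosphonoacetate | CCOC(=O)CP(=O)(OCC)OCC | starting material
18 | ethyl 3-(4-benzyloxy-3-methoxyphenyl)-2-(diethoxyphosphoryl)propanoate (racemic) | CCOC(=O)C(Cc1ccc(OCc2ccccc2)c(OC)c1)P(=O)(OCC)OCC | intermediate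
19 | (tert-butyldimethylsilyloxy)acetaldehyde | O=CCO[Si](C)(C)C(C)(C)C | starting material
20 | ethyl (E)-2-[(4-benzyloxy-3-methoxyphenyl)methyl]-4-(tert-butyldimethylsilyloxy)but-2-enoate | CCOC(=O)/C(Cc1ccc(OCc2ccccc2)c(OC)c1)=C/CO[Si](C)(C)C(C)(C)C | intermediate
21 | (E)-2-[(4-benzyloxy-3-methoxyphenyl)methyl]-4-(tert-butyldimethylsilyloxy)but-2-en-1-ol | OC/C(Cc1ccc(OCc2ccccc2)c(OC)c1)=C/CO[Si](C)(C)C(C)(C)C | intermediate
22 | [(2R,3R)-2-[(4-benzyloxy-3-methoxyphenyl)methyl]-3-[(tert-butyldimethylsilyloxy)methyl]oxiran-2-yl]methanol | OC[C@@]1(Cc2ccc(OCc3ccccc3)c(OC)c2)O[C@@H]1CO[Si](C)(C)C(C)(C)C | intermediate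
23 | (2S,3S)-2-[(4-benzyloxy-3-methoxyphenyl)methyl]-3-[(tert-butyldimethylsilyloxy)methyl]pent-4-ene-1,2-diol | C=C[C@@H](CO[Si](C)(C)C(C)(C)C)[C@](O)(CO)Cc1ccc(OCc2ccccc2)c(OC)c1 | intermediate
24 | (2S,3S)-3-[(4-benzyloxy-3-methoxyphenyl)methyl]-2-[(tert-butyldimethylsilyloxy)methyl]-3,4-dihydroxybutanal | O=C[C@@H](CO[Si](C)(C)C(C)(C)C)[C@](O)(CO)Cc1ccc(OCc2ccccc2)c(OC)c1 | intermediate (not isolated)
25 | (3S,4S)-4-[(4-benzyloxy-3-methoxyphenyl)methyl]-3-[(tert-butyldimethylsilyloxy)methyl]oxolane-2,4-diol (both anomers) | OC1OC[C@](O)(Cc2ccc(OCc3ccccc3)c(OC)c2)[C@@H]1CO[Si](C)(C)C(C)(C)C | intermediate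
26 | (3S,4S)-4-[(4-benzyloxy-3-methoxyphenyl)methyl]-3-[(tert-butyldimethylsilyloxy)methyl]-4-hydroxyoxolan-2-one | O=C1OC[C@](O)(Cc2ccc(OCc3ccccc3)c(OC)c2)[C@@H]1CO[Si](C)(C)C(C)(C)C | intermediate
27 | (3S,4S)-4-[(4-benzyloxy-3-methoxyphenyl)methyl]-3-[(tert-butyldimethylsilyloxy)methyl]-4-(triethylsilyloxy)oxolan-2-one | O=C1OC[C@](O[Si](CC)(CC)CC)(Cc2ccc(OCc3ccccc3)c(OC)c2)[C@@H]1CO[Si](C)(C)C(C)(C)C | intermediate
28 | [(2R,3R)-2-(4-benzyloxy-3-methoxyphenyl)-3-[(tert-butyldimethylsilyloxy)methyl]-7-methoxy-2,3-dihydro-1-benzofuran-5-yl]lithium | [Li]c1cc(OC)c2c(c1)[C@H](CO[Si](C)(C)C(C)(C)C)[C@H](c1ccc(OCc3ccccc3)c(OC)c1)O2 | intermediate (not isolated)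
29 | hemiketal: (3S,4S)-2-aryl-4-[(4-benzyloxy-3-methoxyphenyl)methyl]-3-[(tert-butyldimethylsilyloxy)methyl]-4-(triethylsilyloxy)oxolan-2-ol, aryl = the dihydrobenzofuran-5-yl group of 28 (both anomers) | OC1(c2cc(OC)c3c(c2)[C@H](CO[Si](C)(C)C(C)(C)C)[C@H](c2ccc(OCc4ccccc4)c(OC)c2)O3)OC[C@](O[Si](CC)(CC)CC)(Cc2ccc(OCc3ccccc3)c(OC)c2)[C@@H]1CO[Si](C)(C)C(C)(C)C | intermediate
30 | 2-aryl oxocarbenium ion derived from 29 by loss of hydroxide at C2 | C1(c2cc(OC)c3c(c2)[C@H](CO[Si](C)(C)C(C)(C)C)[C@H](c2ccc(OCc4ccccc4)c(OC)c2)O3)=[O+]C[C@](O[Si](CC)(CC)CC)(Cc2ccc(OCc3ccccc3)c(OC)c2)[C@@H]1CO[Si](C)(C)C(C)(C)C | intermediate (not isolated)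
31 | (2R,3R,4S)-2-aryl-4-[(4-benzyloxy-3-methoxyphenyl)methyl]-3-[(tert-butyldimethylsilyloxy)methyl]-4-(triethylsilyloxy)oxolane, aryl = the dihydrobenzofuran-5-yl group of 28 | COc1cc(C[C@@]2(O[Si](CC)(CC)CC)CO[C@@H](c3cc(OC)c4c(c3)[C@H](CO[Si](C)(C)C(C)(C)C)[C@H](c3ccc(OCc5ccccc5)c(OC)c3)O4)[C@H]2CO[Si](C)(C)C(C)(C)C)ccc1OCc1ccccc1 | intermediate
32 | (3S,4R,5R)-5-[(2R,3R)-2-(4-benzyloxy-3-methoxyphenyl)-3-(hydroxymethyl)-7-methoxy-2,3-dihydro-1-benzofuran-5-yl]-3-[(4-benzyloxy-3-methoxyphenyl)methyl]-4-(hydroxymethyl)oxolan-3-ol | COc1cc(C[C@@]2(O)CO[C@@H](c3cc(OC)c4c(c3)[C@H](CO)[C@H](c3ccc(OCc5ccccc5)c(OC)c3)O4)[C@H]2CO)ccc1OCc1ccccc1 | intermediate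
33 | (3S,4R,5R)-5-[(2R,3R)-2-(4-hydroxy-3-methoxyphenyl)-3-(hydroxymethyl)-7-methoxy-2,3-dihydro-1-benzofuran-5-yl]-3-[(4-hydroxy-3-methoxyphenyl)methyl]-4-(hydroxymethyl)oxolan-3-ol | COc1cc(C[C@@]2(O)CO[C@@H](c3cc(OC)c4c(c3)[C@H](CO)[C@H](c3ccc(O)c(OC)c3)O4)[C@H]2CO)ccc1O | target

## Step count and least certain steps

Total step count: 21. Longest linear sequence: 13 steps (15 to 33, steps 9–17 and 18–21); the arene line from 1 is 12 steps (steps 1–8 and 18–21).

Step 6 (key step). The most likely failures are a 1,2-shift of the C2' hydrogen in a free carbene (aromatisation to the flavone), carbene insertion into the O–H bond of the solvent, and unselective protonation of ester enol 11, which would erode the cis relation; this cannot be repaired by epimerisation because base opens the ring. The fallback sets out from phenol 2 and bromide 16 and returns at 12 by a different bond construction, a carbenoid C–H insertion of a type known to give cis-2-aryl-2,3-dihydrobenzofuran-3-carboxylates. O-alkylation of 2 with 16 (K2CO3, DMF) gives 1-[2-[(4-benzyloxy-3-methoxyphenyl)methoxy]-5-bromo-3-methoxyphenyl]ethanone F1. A Willgerodt–Kindler reaction (S8, morpholine, 130 °C) gives the thioacetomorpholide F2, and KOH hydrolysis gives the arylacetic acid F3. MeI/K2CO3 gives the methyl arylacetate F4, and diazo transfer with 4-acetamidobenzenesulfonyl azide and DBU gives the methyl aryldiazoacetate F5. Rh2(S-PTTL)4, dirhodium tetrakis[N-phthaloyl-(S)-tert-leucinate], or its enantiomer (whichever gives the 2R,3S product), in toluene at −60 °C, should then insert the carbenoid into the benzylic O–CH2 bond and give 12.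

Step 5. The oxime route may lose material or stereochemical purity by base-induced tautomerisation of 8 towards the aromatic 3-(hydroxyamino)flavone (which destroys C2), or by N-chlorination and hydrolysis in place of N-amination. The fallback sets out from flavanone 7 and returns at 9 without the oxime, by detrifluoroacetylative diazo transfer. LiN(SiMe3)2 in THF at −78 °C followed by CF3CO2CH2CF3 gives (2R)-2-(4-benzyloxy-3-methoxyphenyl)-6-bromo-8-methoxy-3-(trifluoroacetyl)chroman-4-one F6; the enolate is formed and acylated in the cold to outrun retro-oxa-Michael opening. MeSO2N3 and Et3N in MeCN–H2O then give 9.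

Step 14. SN2 attack at C3 is slowed by the neighbouring quaternary epoxide carbon and the silyloxymethyl group, so opening by bromide from the magnesium salt or Lewis-acid rearrangement of the epoxide may compete. The fallback sets out from 22 and returns at 23 using hydroxyl-directed delivery. Et2AlC≡CSiMe3 (from Me3SiC≡CLi and Et2AlCl) in toluene at 0 °C binds the hydroxyl of 22 and should deliver the alkynyl group to C3 with inversion, giving (2S,3S)-2-[(4-benzyloxy-3-methoxyphenyl)methyl]-3-[(tert-butyldimethylsilyloxy)methyl]-5-(trimethylsilyl)pent-4-yne-1,2-diol F7. K2CO3 in MeOH gives the terminal alkyne F8, and semihydrogenation (H2, Pd/CaCO3 poisoned with Pb(OAc)2, quinoline) gives 23.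

Step 19. The Lewis acid may ionise the C2'–O1' bond of the cis-dihydrobenzofuran (epimerisation towards trans), oxocarbenium ion 30 may lose a proton to an enol ether (scrambling C3), or hydride delivery may be incompletely face-selective. The fallback sets out from 29 and returns at 31 without a Lewis acid, setting C2 under reagent control. Corey–Bakshi–Shibata reduction of the open keto form of 29 (BH3·SMe2 with the (R)- or (S)-B-methyl diphenylprolinol oxazaborolidine, whichever gives the carbinol that matches C2 of 31) gives the 1,4-diol F9. Selective sulfonylation of the primary hydroxyl (TsCl, pyridine, 0 °C) gives monotosylate F10, and NaH in THF closes the ring by attack of the C2 alkoxide on C5, with retention at C2, to give 31.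

Step 21. Hydrogenolysis may go on after debenzylation and cleave the benzylic C2–O1 or C2'–O1' bond (ring opening of the oxolane or the dihydrobenzofuran). The fallback sets out from 32 and returns at 33 by a non-reductive dealkylation: BCl3 with pentamethylbenzene as cation scavenger, CH2Cl2, −78 °C; no new compound lies on the way.

## Further compounds

F1 | step 6 | 1-[2-[(4-benzyloxy-3-methoxyphenyl)methoxy]-5-bromo-3-methoxyphenyl]ethanone | CC(=O)c1cc(Br)cc(OC)c1OCc1ccc(OCc2ccccc2)c(OC)c1
F2 | step 6 | 2-[2-[(4-benzyloxy-3-methoxyphenyl)methoxy]-5-bromo-3-methoxyphenyl]-1-(morpholin-4-yl)ethanethione | S=C(Cc1cc(Br)cc(OC)c1OCc1ccc(OCc2ccccc2)c(OC)c1)N1CCOCC1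
F3 | step 6 | 2-[2-[(4-benzyloxy-3-methoxyphenyl)methoxy]-5-bromo-3-methoxyphenyl]acetic acid | OC(=O)Cc1cc(Br)cc(OC)c1OCc1ccc(OCc2ccccc2)c(OC)c1
F4 | step 6 | methyl 2-[2-[(4-benzyloxy-3-methoxyphenyl)methoxy]-5-bromo-3-methoxyphenyl]acetate | COC(=O)Cc1cc(Br)cc(OC)c1OCc1ccc(OCc2ccccc2)c(OC)c1
F5 | step 6 | methyl 2-[2-[(4-benzyloxy-3-methoxyphenyl)methoxy]-5-bromo-3-methoxyphenyl]-2-diazoacetate | COC(=O)C(=[N+]=[N-])c1cc(Br)cc(OC)c1OCc1ccc(OCc2ccccc2)c(OC)c1
F6 | step 5 | (2R)-2-(4-benzyloxy-3-methoxyphenyl)-6-bromo-8-methoxy-3-(trifluoroacetyl)chroman-4-one | Brc1cc(OC)c2c(c1)C(=O)C(C(=O)C(F)(F)F)[C@H](c1ccc(OCc3ccccc3)c(OC)c1)O2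
F7 | step 14 | (2S,3S)-2-[(4-benzyloxy-3-methoxyphenyl)methyl]-3-[(tert-butyldimethylsilyloxy)methyl]-5-(trimethylsilyl)pent-4-yne-1,2-diol | C[Si](C)(C)C#C[C@@H](CO[Si](C)(C)C(C)(C)C)[C@](O)(CO)Cc1ccc(OCc2ccccc2)c(OC)c1
F8 | step 14 | (2S,3S)-2-[(4-benzyloxy-3-methoxyphenyl)methyl]-3-[(tert-butyldimethylsilyloxy)methyl]pent-4-yne-1,2-diol | C#C[C@@H](CO[Si](C)(C)C(C)(C)C)[C@](O)(CO)Cc1ccc(OCc2ccccc2)c(OC)c1
F9 | step 19 | open 1,4-diol of 31: aryl carbinol at C2 (configuration as C2 of 31), free primary hydroxyl at C5, silyl ethers as in 29 | COc1cc(C[C@@](O[Si](CC)(CC)CC)(CO)[C@H](CO[Si](C)(C)C(C)(C)C)[C@@H](O)c2cc(OC)c3c(c2)[C@H](CO[Si](C)(C)C(C)(C)C)[C@H](c2ccc(OCc4ccccc4)c(OC)c2)O3)ccc1OCc1ccccc1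
F10 | step 19 | primary 4-methylbenzenesulfonate of F9 | COc1cc(C[C@@](O[Si](CC)(CC)CC)(COS(=O)(=O)c2ccc(C)cc2)[C@H](CO[Si](C)(C)C(C)(C)C)[C@@H](O)c2cc(OC)c3c(c2)[C@H](CO[Si](C)(C)C(C)(C)C)[C@H](c2ccc(OCc4ccccc4)c(OC)c2)O3)ccc1OCc1ccccc1
F0 | step 21 | none | none
A1 | alternative 1 | target with both phenols and both primary hydroxyls as tert-butyldimethylsilyl ethers, tertiary hydroxyl free | COc1cc(C[C@@]2(O)CO[C@@H](c3cc(OC)c4c(c3)[C@H](CO[Si](C)(C)C(C)(C)C)[C@H](c3ccc(O[Si](C)(C)C(C)(C)C)c(OC)c3)O4)[C@H]2CO[Si](C)(C)C(C)(C)C)ccc1O[Si](C)(C)C(C)(C)C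
A2 | alternative 1 | γ-hydroxy aryl ketone, the open precursor of A1 | COc1cc(C[C@@](O)(CO)[C@H](CO[Si](C)(C)C(C)(C)C)C(=O)c2cc(OC)c3c(c2)[C@H](CO[Si](C)(C)C(C)(C)C)[C@H](c2ccc(O[Si](C)(C)C(C)(C)C)c(OC)c2)O3)ccc1O[Si](C)(C)C(C)(C)C
A3 | alternative 2 | dimethyl cis-2-(4-benzyloxy-3-methoxyphenyl)-7-methoxy-2,3-dihydro-1-benzofuran-3,5-dicarboxylate | COC(=O)c1cc(OC)c2c(c1)[C@H](C(=O)OC)[C@H](c1ccc(OCc3ccccc3)c(OC)c1)O2
A4 | alternative 2 | methyl 7-methoxy-1-benzofuran-5-carboxylate | COC(=O)c1cc(OC)c2occc2c1
A5 | alternative 2 | 1-(benzyloxy)-4-iodo-2-methoxybenzene | COc1cc(I)ccc1OCc1ccccc1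
A6 | alternative 3 | cis-fused furofuranone with endo aryl at C2 and exo aryl on the lactone ring | COc1cc([C@@H]5[C@@]2(O[Si](C)(C)C)CO[C@@H](c3cc(OC)c4c(c3)[C@H](COCc3ccccc3)[C@H](c3ccc(OCc6ccccc6)c(OC)c3)O4)[C@H]2C(=O)O5)ccc1OCc1ccccc1
A7 | alternative 3 | α-diazo lactone, the precursor of A6, with the dihydrobenzofuranylmethyl ether on the quaternary carbon | COc1cc([C@H]2OC(=O)C(=[N+]=[N-])[C@]2(O[Si](C)(C)C)COCc3cc(OC)c4c(c3)[C@H](COCc3ccccc3)[C@H](c3ccc(OCc5ccccc5)c(OC)c3)O4)ccc1OCc1ccccc1
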